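## Retrosynthetic overview

1. The SMILES reads as (3R,3aS,6R,6aS): the 3a-OH and 6a-H are anti, so the ring junction is trans and ring A must be closed last by an irreversible SN2 etherification (cut O2–C1 → triol 9).
2. Triol 9 ⇒ α-hydroxy aldehyde 7 + aryl Grignard 8 (the C3 carbinol is set by chelation control).
3. Aldehyde 7 ⇒ ring B oxolane 6 ⇒ enal 4 + hydroxy ketone 3 by an enantioselective oxa-Michael (C–O)/aldol domino that sets three stereocentres with the two side arms anti.
4. Hydroxy ketone 3 ⇒ bromo ketone 1.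
5. Ring order: ring B (the oxolane carrying the C6 aryl) first, ring A (the oxolane carrying the C3 aryl, trans-fused) last.

Assumption: the SMILES is taken literally (trans-fused junction, not the cis-fused gmelinol skeleton), and 1, 4 and 8 are treated as catalogue chemicals.

## Route

Step 1
Reactants: 1 3-bromo-1,1-dimethoxypropan-2-one
Product: 3 3-hydroxy-1,1-dimethoxypropan-2-one, via formate ester 2 (not isolated)
Conditions: HCO2K (2 equiv), MeOH, reflux
Reagents that add atoms: potassium formate, [K+].[O-]C=O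
Why: SN2 displacement of the α-bromo ketone by formate, then in situ methanolysis of the formate ester (formate route to α-hydroxy ketones); no stereocentre is involved.

Step 2
Reactants: 3 3-hydroxy-1,1-dimethoxypropan-2-one; 4 (E)-3-(3,4-dimethoxyphenyl)prop-2-enal
Product: 6 (3S,4S,5R)-5-(3,4-dimethoxyphenyl)-3-(dimethoxymethyl)-4-(hydroxymethyl)oxolan-3-ol, via aldol aldehyde 5 (not isolated)
Conditions: (R)-2-[bis(3,5-bis(trifluoromethyl)phenyl)(trimethylsilyloxy)methyl]pyrrolidine (20 mol %), PhCO2H (10 mol %), CHCl3, 0 °C → rt; then NaBH4, MeOH, −20 °C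
Reagents that add atoms: none
Why: Proposed new method: the iminium ion of 4 takes the hydroxyl of 3 on the enal face left open by the (R)-diaryl(silyloxy)methyl group (oxa-Michael, C–O bond, sets C5 as R), the enamine so formed closes by a 5-exo intramolecular aldol onto the ketone from the same face (aryl and formyl trans) with the ketone oxygen turned toward the iminium nitrogen and the bulky dimethoxymethyl group away from the catalyst (hydroxyl cis and acetal trans to formyl), and NaBH4 traps the β-hydroxy aldehyde before it can dehydrate; the closest known reaction type is the diarylprolinol silyl ether catalysed oxa-Michael/aldol/hemiacetalisation domino of dihydroxyacetone dimer with enals, which has not been shown for an α-hydroxy ketone that cannot hemiacetalise.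

Step 3
Reactants: 6 (3S,4S,5R)-5-(3,4-dimethoxyphenyl)-3-(dimethoxymethyl)-4-(hydroxymethyl)oxolan-3-ol
Product: 7 (3S,4S,5R)-5-(3,4-dimethoxyphenyl)-3-hydroxy-4-(hydroxymethyl)oxolane-3-carbaldehyde
Conditions: 1 M aq. HCl, THF, 25 °C; used crude and cold
Reagents that add atoms: water, O
Why: Acid-catalysed acetal hydrolysis; the aldehyde sits on a fully substituted carbon, so nothing can epimerise and the three ring stereocentres are untouched.

Step 4
Reactants: 7 (3S,4S,5R)-5-(3,4-dimethoxyphenyl)-3-hydroxy-4-(hydroxymethyl)oxolane-3-carbaldehyde; 8 3,4-dimethoxyphenylmagnesium bromide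
Product: 9 (3S,4S,5R)-5-(3,4-dimethoxyphenyl)-3-[(R)-(3,4-dimethoxyphenyl)(hydroxy)methyl]-4-(hydroxymethyl)oxolan-3-ol
Conditions: 8 (3.5 equiv), THF, −78 → −20 °C; aq. NH4Cl
Reagents that add atoms: none
Why: Chelation-controlled (Cram cyclic model) Grignard addition: the tertiary magnesium alkoxide and the aldehyde oxygen form a five-membered chelate and the aryl group enters from the face flanked by the ring CH2 (C2), away from the substituted C4 and the C5 aryl group, which gives the (R)-carbinol while the ring stereocentres are untouched.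

Step 5
Reactants: 9 (3S,4S,5R)-5-(3,4-dimethoxyphenyl)-3-[(R)-(3,4-dimethoxyphenyl)(hydroxy)methyl]-4-(hydroxymethyl)oxolan-3-ol
Product: 11 (3R,3aS,6R,6aS)-3,6-bis(3,4-dimethoxyphenyl)tetrahydro-1H,3H-furo[3,4-c]furan-3a(4H)-ol, via primary tosylate 10 (not isolated)
Conditions: TsCl (1.1 equiv), Et3N, DMAP (cat.), CH2Cl2, 0 °C; then NaH (1.1 equiv), THF (0.01 M), 0 → 45 °C; base-washed silica
Reagents that add atoms: none
Why: Selective sulfonylation of the only primary hydroxyl and intramolecular Williamson etherification (5-exo-tet SN2) by the more acidic benzylic alkoxide; the displacement is irreversible, proceeds with retention at the carbinol carbon and no change at the other stereocentres, and so converts the anti disposition of the two side arms of 9 into the trans ring fusion, the 4-exo closure of the tertiary alkoxide to an oxetane being slower.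

## Compound list

1 | 3-bromo-1,1-dimethoxypropan-2-one | COC(OC)C(=O)CBr | starting material
2 | 3,3-dimethoxy-2-oxopropyl formate | COC(OC)C(=O)COC=O | intermediate
3 | 3-hydroxy-1,1-dimethoxypropan-2-one | COC(OC)C(=O)CO | intermediate
4 | (E)-3-(3,4-dimethoxyphenyl)prop-2-enal | COc1ccc(/C=C/C=O)cc1OC | starting material
5 | (2R,3S,4S)-2-(3,4-dimethoxyphenyl)-4-(dimethoxymethyl)-4-hydroxyoxolane-3-carbaldehyde | COC(OC)[C@@]1(O)CO[C@@H](c2ccc(OC)c(OC)c2)[C@@H]1C=O | intermediate
6 | (3S,4S,5R)-5-(3,4-dimethoxyphenyl)-3-(dimethoxymethyl)-4-(hydroxymethyl)oxolan-3-ol | COC(OC)[C@@]1(O)CO[C@@H](c2ccc(OC)c(OC)c2)[C@@H]1CO | intermediate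
7 | (3S,4S,5R)-5-(3,4-dimethoxyphenyl)-3-hydroxy-4-(hydroxymethyl)oxolane-3-carbaldehyde | O=C[C@@]1(O)CO[C@@H](c2ccc(OC)c(OC)c2)[C@@H]1CO | intermediate
8 | 3,4-dimethoxyphenylmagnesium bromide | COc1ccc([Mg]Br)cc1OC | starting material
9 | (3S,4S,5R)-5-(3,4-dimethoxyphenyl)-3-[(R)-(3,4-dimethoxyphenyl)(hydroxy)methyl]-4-(hydroxymethyl)oxolan-3-ol | COc1ccc(cc1OC)[C@@H](O)[C@@]1(O)CO[C@@H](c2ccc(OC)c(OC)c2)[C@@H]1CO | intermediate
10 | [(2R,3S,4S)-2-(3,4-dimethoxyphenyl)-4-[(R)-(3,4-dimethoxyphenyl)(hydroxy)methyl]-4-hydroxyoxolan-3-yl]methyl 4-methylbenzenesulfonate | COc1ccc(cc1OC)[C@@H](O)[C@@]1(O)CO[C@@H](c2ccc(OC)c(OC)c2)[C@@H]1COS(=O)(=O)c3ccc(C)cc3 | intermediate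
11 | (3R,3aS,6R,6aS)-3,6-bis(3,4-dimethoxyphenyl)tetrahydro-1H,3H-furo[3,4-c]furan-3a(4H)-ol | COc1ccc([C@H]2OC[C@H]3[C@H](c4ccc(OC)c(OC)c4)OC[C@]23O)cc1OC | target

## Step count and risks

Total step count: 5. Longest linear sequence: 5 steps (1 → 3 → 6 → 7 → 9 → 11).

Steps most likely to fail:

**Step 2 (proposed new domino).** The risks are the wrong epimer at the tertiary carbinol, dehydration of the aldol, or low ee. The fallback uses known chemistry only, sets out from 4 and comes back at 7. Under the published conditions for the dihydroxyacetone domino (dihydroxyacetone dimer, the same (R)-catalyst, PhCO2H, CHCl3), 4 gives the cis-fused lactol (3aR,6R,6aS)-6-(3,4-dimethoxyphenyl)tetrahydro-1H,3H-furo[3,4-c]furan-1,3a(4H)-diol F1, in which the aryl-bearing carbon and its neighbour already have the needed configuration. NaBH4 in MeOH opens the lactol to (3S,4S,5R)-5-(3,4-dimethoxyphenyl)-3,4-bis(hydroxymethyl)oxolan-3-ol F2. NaIO4 in aqueous THF cleaves the tertiary–primary glycol, which erases the unwanted carbinol centre, and gives (4S,5R)-5-(3,4-dimethoxyphenyl)-4-(hydroxymethyl)oxolan-3-one F3. Vinylmagnesium bromide with CeCl3 at −78 °C adds to the ketone anti to the neighbouring hydroxymethyl arm and gives (3S,4S,5R)-5-(3,4-dimethoxyphenyl)-3-ethenyl-4-(hydroxymethyl)oxolan-3-ol F4. Ozonolysis (O3, CH2Cl2–MeOH, pyridine, −78 °C; Me2S) then delivers 7.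

**Step 4 (facial selectivity of the aryl addition).** The two faces of the chelate differ only modestly, so the (S)-carbinol may dominate. The fallback sets out from 9 (as the crude epimer mixture of step 4) and comes back at 9. DDQ in CH2Cl2 oxidises only the electron-rich benzylic carbinol to (3,4-dimethoxyphenyl)[(3S,4S,5R)-5-(3,4-dimethoxyphenyl)-3-hydroxy-4-(hydroxymethyl)oxolan-3-yl]methanone F5. Zn(BH4)2 in Et2O at −20 °C then reduces the ketone through the same five-membered chelate but delivers hydride where the Grignard delivered aryl, so the sense of induction is reversed and the (R)-carbinol 9 results.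

**Step 5 (strained trans-fused closure).** The closure may be slow, and the tertiary alkoxide may compete to give an oxetane. The fallback sets out from 10, this time isolated after the tosylation, and comes back at 11. NaI in acetone at 50 °C gives (R)-(3,4-dimethoxyphenyl)[(3S,4S,5R)-5-(3,4-dimethoxyphenyl)-3-hydroxy-4-(iodomethyl)oxolan-3-yl]methanol F6. AgOTf with 2,6-di-tert-butylpyridine in CH2Cl2 at 0 °C → rt abstracts iodide and lets the neutral benzylic hydroxyl close the five-membered ring without any alkoxide present.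

Further compounds
F1 | step 2 | (3aR,6R,6aS)-6-(3,4-dimethoxyphenyl)tetrahydro-1H,3H-furo[3,4-c]furan-1,3a(4H)-diol | OC1OC[C@]2(O)CO[C@@H](c3ccc(OC)c(OC)c3)[C@H]12
F2 | step 2 | (3S,4S,5R)-5-(3,4-dimethoxyphenyl)-3,4-bis(hydroxymethyl)oxolan-3-ol | OC[C@H]1[C@H](c2ccc(OC)c(OC)c2)OC[C@@]1(O)CO
F3 | step 2 | (4S,5R)-5-(3,4-dimethoxyphenyl)-4-(hydroxymethyl)oxolan-3-one | OC[C@H]1[C@H](c2ccc(OC)c(OC)c2)OCC1=O
F4 | step 2 | (3S,4S,5R)-5-(3,4-dimethoxyphenyl)-3-ethenyl-4-(hydroxymethyl)oxolan-3-ol | C=C[C@@]1(O)CO[C@@H](c2ccc(OC)c(OC)c2)[C@@H]1CO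
F5 | step 4 | (3,4-dimethoxyphenyl)[(3S,4S,5R)-5-(3,4-dimethoxyphenyl)-3-hydroxy-4-(hydroxymethyl)oxolan-3-yl]methanone | COc1ccc(cc1OC)C(=O)[C@@]1(O)CO[C@@H](c2ccc(OC)c(OC)c2)[C@@H]1CO
F6 | step 5 | (R)-(3,4-dimethoxyphenyl)[(3S,4S,5R)-5-(3,4-dimethoxyphenyl)-3-hydroxy-4-(iodomethyl)oxolan-3-yl]methanol | COc1ccc(cc1OC)[C@@H](O)[C@@]1(O)CO[C@@H](c2ccc(OC)c(OC)c2)[C@@H]1CI
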